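## Analysis of the target

(M)-Bisoflavolin D (C30H18O10) is the dehydrodimer of genistein (A4). It holds two 5,7,4'-trihydroxyisoflavone units. The first has benzo ring A, pyranone ring C and pendant ring B (C1'–C6'); the second has rings A'', C'' and B'' (C2''–C8a'', C1'''–C6'''). One bond joins them, from C3' of ring B to C8'' of ring A''.

There is no stereocentre. The only stereogenic element is the C3'–C8'' axis, flanked by O4'H and C2'–H on ring B and by O7''H and the ring oxygen O1'' (on C8a'') on ring A''. C4' outranks C2' and C8a'' outranks C7''. M therefore means a negative C4'–C3'–C8''–C8a'' torsion, that is, a positive torsion between the two hydroxyl-bearing carbons C4' and C7''.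

Three small oxygen substituents and one hydrogen give only a moderate barrier, so the axis should be set late, secured until the end and released under mild conditions. The sensitive groups are six oxidisable phenols (acidity 7-OH > 4'-OH >> chelated 5-OH) and two pyranones. Their unsubstituted C2 and C2'' add hard nucleophiles and open with hydroxide, which rules out aryllithium chemistry.

The real difficulty is site selection. Each unit offers C6, C8, C3', C5' and its oxygens for coupling, and the target needs a single cross-combination between two identical monomers.

The feature exploited here is the array O4'–C4'–C3'–C8''–C7''–O7''. Both carbons of the missing bond lie ortho to a phenolic oxygen that can be addressed selectively. A chiral three-carbon bridge from O4' to O7'' holds C3' next to C8'', makes the choice C3'/C5' meaningless (they are homotopic), reduces the site problem to C8'' against C6'', and dictates the sense of twist.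

## Retrosynthetic reasoning

**8 ⇒ 7.** Six O–C(alkyl) bonds are cut: four O–CH3 bonds (O5, O7, O5'', O4''') and the two O–CH bonds of an anti-pentane-2,4-diyl bridge between O4' and O7''. The bridge carbons are secondary alkyl aryl ethers and fall to the same Lewis acid as the methyl ethers, so removing the bridge costs no step of its own. The forward reaction must touch no bond at the axis and must stay at or below room temperature.

**7 ⇒ 6.** The C3'–C8'' bond is cut and both carbons return to C–H. This is the only C–C bond that the target has beyond two monomers, and it carries the only stereogenic element. Cutting it inside the bridge turns an intermolecular cross-coupling of near-identical partners into a ring closure in which only two positions of ring A'' can reach ring B. The forward step must remove two hydrogens, close a nine-membered ring, choose C8'' over C6'' and set M.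

**6 ⇒ 5.** The two O–CH3 bonds at O5 and O5'' are cut. These caps are needed only for the oxidation: they remove free phenols and shield C6''. They go on last because the chelated hydroxyls are inert in the etherifications before, so no earlier protection step is needed.

**5 ⇒ 3 + 4.** The O4'–CH bond is cut. Compound 4 has one unchelated phenol, exactly the oxygen ortho to C3', and its 7-oxygen is already capped. The forward etherification must invert the free carbinol of 3 cleanly.

**3 ⇒ 1 + 2.** The O7''–CH bond is cut. Compound 1 has one acidic phenol, exactly the oxygen ortho to C8'', and its 4'''-oxygen is already capped. Compound 2 is C2-symmetric, so either hydroxyl gives the same monoether. Two inversions turn the anti-diol into the anti-bridge of opposite configuration.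

## Alternatives that were turned down

**Alternative 1:** the textbook cut of C3'–C8'' between two pre-functionalised, fully protected monomers.
- Forward key step: palladium-catalysed Suzuki–Miyaura coupling of the 8-iodide A1 with the 3'-boronic ester A2. This gives the racemic hexamethyl ether A3, followed by demethylation and separation of the atropisomers.
- Ring B cannot be halogenated or borylated beside the far more nucleophilic ring A, so A2 needs a de novo isoflavone synthesis from a pre-halogenated building block.
- The palladium aryl at C8'' carries two ortho oxygens and meets an ortho-alkoxy boronate, which favours protodeboronation.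
- Nothing in A1 or A2 controls the axis, so half of the material is lost.
- The count would be roughly twice that of the chosen route.

**Alternative 2:** the same bond cut with nothing on either carbon and no bridge.
- Forward key step: one-electron oxidation of unprotected genistein A4, a biomimetic phenol coupling, straight to 8.
- The phenoxyl radicals of A4 carry spin at C3', C5', C6, C8 and on oxygen, so the wanted pairing is one of many C–C and C–O combinations.
- The dimers are at least as easily oxidised as A4.
- No element outside an enzyme pocket selects the cross-combination or the sense of the axis. The single step would be paid for by an undefendable separation.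

**Alternative 3:** the biaryl bond is made early and the two pyranone rings are cut instead (O1–C2, C2–C3, O1''–C2'', C2''–C3''), back to the bis-deoxybenzoin A5.
- Forward key step: a double one-carbon insertion (Vilsmeier-type formylation and cyclodehydration) that closes rings C and C'' in one operation.
- The ketone on the central ring of A5 lies between two different hydroxyls. Closure through one gives the skeleton of 8; closure through the other gives the 3',6''-linked isomer A6. Nothing in A5 biases this choice.
- The site problem is therefore only moved, and the axis stays uncontrolled.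
- Building the octaphenol A5 needs two acylations of polyphenols plus a biaryl coupling of its own.

Key step: step 4

Assumption: the SMILES string cannot express the axis, so the descriptor M of the name is taken as binding and is carried in the names of 7 and 8; the axis is taken to be configurationally stable at or below room temperature, as a fixed descriptor implies.

## Route

Step 1
Reactants: 1 biochanin A (5,7-dihydroxy-3-(4-methoxyphenyl)-4H-chromen-4-one); 2 anti-pentane-2,4-diol as a single enantiomer, chosen for the axis of the target
Product: 3 5-hydroxy-7-[(syn-4-hydroxypentan-2-yl)oxy]-3-(4-methoxyphenyl)-4H-chromen-4-one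
Conditions: 2 (3 equiv), PPh3, DIAD, THF, 0 °C to 20 °C
Reagents that add atoms: none
Why: Mitsunobu etherification; only the acidic 7-OH of 1 reacts because the 5-OH is locked in a hydrogen bond to C4=O, and the excess of C2-symmetric 2 holds the reaction at the monoether. The SN2 displacement inverts the ether carbon, and the other carbinol keeps its configuration.

Step 2
Reactants: 3 monoether from step 1; 4 prunetin (5-hydroxy-3-(4-hydroxyphenyl)-7-methoxy-4H-chromen-4-one)
Product: 5 anti-2-{[5-hydroxy-3-(4-methoxyphenyl)-4-oxo-4H-chromen-7-yl]oxy}-4-[4-(5-hydroxy-7-methoxy-4-oxo-4H-chromen-3-yl)phenoxy]pentane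
Conditions: PPh3, DIAD, THF, 0 °C to 40 °C
Reagents that add atoms: none
Why: Second Mitsunobu etherification; the 4'-OH is the only unchelated phenol of 4, and the chelated hydroxyls of 3 and 4 do not compete. SN2 inversion turns the remaining carbinol into the second ether carbon.

Step 3
Reactants: 5 bridged bis-isoflavone with two chelated hydroxyls
Product: 6 anti-2-{[5-methoxy-3-(4-methoxyphenyl)-4-oxo-4H-chromen-7-yl]oxy}-4-[4-(5,7-dimethoxy-4-oxo-4H-chromen-3-yl)phenoxy]pentane
Conditions: MeI (6 equiv), K2CO3 (6 equiv), DMF, 40 °C
Reagents that add atoms: iodomethane, CI
Why: Williamson O-methylation of the two chelated phenols under forcing but weakly basic conditions that leave the pyranones closed. The caps remove the easily oxidised phenols before the electrolysis, and the 5''-methoxy group shields C6''.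

Step 4
Reactants: 6 open bridged bis-isoflavone tetramethyl ether
Product: 7 (M)-4',7''-O,O-(anti-pentane-2,4-diyl)-5,7,5'',4'''-tetra-O-methylbisoflavolin D (C3'–C8'' biaryl inside a nine-membered dibenzo-1,5-dioxonine ring)
Conditions: boron-doped diamond anode, Pt cathode, undivided cell, constant current (about 5 mA cm-2, 2.2 F mol-1), Bu4NPF6 (0.1 M), HFIP (1,1,1,3,3,3-hexafluoropropan-2-ol), 2 mM, 20 °C
Reagents that add atoms: none
Why: Proposed new method: anodic dehydrogenative aryl–aryl coupling across a chiral diether bridge, closest to three known reaction types, namely anodic arene–arene coupling of aryl ethers in HFIP, oxidative coupling of two galloyl esters held on a sugar diol, and Ullmann closure of bis(2-iodoaryl) ethers of this same diol. One-electron oxidation of 6 gives an aryl ether radical cation that HFIP keeps alive long enough for a medium-ring closure; with the hole on ring B the charge sits ortho to O4' (the para position C1' is blocked), C8'' of ring A'' attacks C3', and loss of a proton, a second electron and a second proton restores both arenes while the protons are reduced to H2 at the cathode. The step closes one ring, the nine-membered 1,5-dioxonine made of C3', C4', O4', the three bridge carbons, O7'', C7'' and C8'', by attack of an arene on a radical cation with both reacting carbons inside the new ring. The only new stereogenic element, the axis, is controlled by the two stereogenic bridge carbons: in the closing ring each carbinol hydrogen has to eclipse its aryl–oxygen bond and each methyl group has to point outwards, which with the chosen enantiomer of 2 is possible only for a positive C4'–C3'–C8''–C7'' torsion, that is for M, whereas the opposite twist presses both methyl groups against the arenes. Ring B poses no site problem because C3' and C5' are homotopic; on ring A'' the bridge allows only C6'' and C8'', and C8'' is favoured because C6'' is buried between O7'' and the 5''-methoxy group, whose methyl is turned towards C6'' by the peri carbonyl, and because electrophiles attack 5,7-dialkoxychromones at C8. Chemoselectivity among the four arenes rests on the bridge: holes on ring B'' or ring A exchange by electron transfer and find no partner within reach, and the high dilution suppresses intermolecular coupling. The charge is limited to little more than 2 F per mol to spare 7 from further oxidation, and once closed the bridge forbids rotation through the anti-periplanar pathway, so the axis of 7 is secured.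

Step 5
Reactants: 7 bridged (M)-biaryl tetramethyl ether
Product: 8 (M)-bisoflavolin D
Conditions: BBr3 (12 equiv), CH2Cl2, −78 °C to 20 °C; then H2O, 0 °C
Reagents that add atoms: none
Why: Lewis-acid cleavage of aryl alkyl ethers; the secondary bridge carbons and the chelated 5- and 5''-methyl ethers fall at low temperature, and the 7- and 4'''-methyl ethers fall on warming, so six C–O bonds are cut in one operation. No bond at the axis is touched, so M should be carried over as long as the mixture is not heated.

## Compound list

1 | biochanin A, 5,7-dihydroxy-3-(4-methoxyphenyl)-4H-chromen-4-one | O=c1c(-c2ccc(OC)cc2)coc2cc(O)cc(O)c12 | starting material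
2 | anti-pentane-2,4-diol (one enantiomer; the structures do not show the hand of this diol or of its derivatives) | CC(O)CC(C)O | starting material
3 | 5-hydroxy-7-[(syn-4-hydroxypentan-2-yl)oxy]-3-(4-methoxyphenyl)-4H-chromen-4-one | CC(O)CC(C)Oc1cc(O)c2c(=O)c(-c3ccc(OC)cc3)coc2c1 | intermediate
4 | prunetin, 5-hydroxy-3-(4-hydroxyphenyl)-7-methoxy-4H-chromen-4-one | O=c1c(-c2ccc(O)cc2)coc2cc(OC)cc(O)c12 | starting material
5 | anti-2-{[5-hydroxy-3-(4-methoxyphenyl)-4-oxo-4H-chromen-7-yl]oxy}-4-[4-(5-hydroxy-7-methoxy-4-oxo-4H-chromen-3-yl)phenoxy]pentane | CC(Oc1ccc(cc1)-c1coc2cc(OC)cc(O)c2c1=O)CC(C)Oc1cc(O)c2c(=O)c(-c3ccc(OC)cc3)coc2c1 | intermediate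
6 | anti-2-{[5-methoxy-3-(4-methoxyphenyl)-4-oxo-4H-chromen-7-yl]oxy}-4-[4-(5,7-dimethoxy-4-oxo-4H-chromen-3-yl)phenoxy]pentane | CC(Oc1ccc(cc1)-c1coc2cc(OC)cc(OC)c2c1=O)CC(C)Oc1cc(OC)c2c(=O)c(-c3ccc(OC)cc3)coc2c1 | intermediate
7 | (M)-4',7''-O,O-(anti-pentane-2,4-diyl)-5,7,5'',4'''-tetra-O-methylbisoflavolin D | CC1CC(C)Oc2cc(OC)c3c(=O)c(-c4ccc(OC)cc4)coc3c2-c2cc(ccc2O1)-c1coc2cc(OC)cc(OC)c2c1=O | intermediate
8 | (M)-bisoflavolin D | O=c1c(-c2ccc(O)c(-c3c(O)cc(O)c4c(=O)c(-c5ccc(O)cc5)coc34)c2)coc2cc(O)cc(O)c12 | target

## Step count and least certain steps

Total step count: 5. Longest linear sequence: 5 steps (1 → 3 → 5 → 6 → 7 → 8).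

**Step 4 (key step, proposed new method).**
- The three oxygen donors of ring A'' are in push–pull conjugation with C4''=O, so the ring closure may be slow. The radical cation could then decay by intermolecular coupling or by loss of a secondary alkyl group.
- Closure through C6'' instead of C8'' and further oxidation of the product are the other likely failures.
- The enantiomer of 2 that delivers the required sense of induction is fixed in a first trial and is used from step 1 on.
- The fallback uses known chemistry: Ullmann coupling of two C–I bonds across the same bridge. It sets out from 3 and 4 and comes back to the route at 7. Compound 3 is methylated at its chelated hydroxyl (MeI, K2CO3) to 7-[(syn-4-hydroxypentan-2-yl)oxy]-5-methoxy-3-(4-methoxyphenyl)-4H-chromen-4-one F1. This is iodinated at the site that electrophiles choose in 5,7-dialkoxychromones (N-iodosuccinimide, CF3CO2H, MeCN) to give the 8-iodide F2. Compound 4 is iodinated through its 4'-phenoxide, which reacts far faster than the neutral chelated ring A (I2, KI, aqueous Na2CO3), to give 3'-iodoprunetin F3. Mitsunobu union of F2 and F3 gives the bridged diiodide F4. Methylation of its chelated hydroxyl gives the fully capped diiodide F5. Activated copper powder in DMF at 110–130 °C then closes the nine-membered ring to 7, with both sites fixed by the halogens and the axis fixed by the bridge, whose enantiomer is again chosen for the twist of 7.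

**Step 5.**
- Once the bridge is cut, the 7- and 4'''-methyl ethers still need hours near room temperature. Slow rotation about the freed axis, perhaps eased by a cyclic borate spanning O4' and O7'', may erode the configuration.
- Incomplete cleavage at O7 and re-alkylation of an electron-rich ring by the secondary cation are further risks.
- The fallback reverses the order of cleavage. It sets out from 7 and comes back at 8. Nucleophilic demethylation (NaSEt, DMF, 110 °C) attacks methyl carbons by SN2 and spares the secondary bridge carbons, and any thiolate addition at C2 reverses on acidification. It should give the bridged tetraphenol F6 with the axis still locked. BCl3 in CH2Cl2 at −78 °C to 0 °C then cuts only the two secondary ethers to give 8.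

**Step 2.**
- Capture of the hindered, β-branched oxyphosphonium ion by the weakly acidic 4'-phenol may be slow, so elimination to an alkene and loss of the valuable alcohol could compete.
- The fallback inverts the order of assembly, so that the demanding second displacement uses the more acidic phenol. It sets out from 2 and 4 and comes back at 5. Mitsunobu reaction of 4 with excess 2 gives 5-hydroxy-3-{4-[(syn-4-hydroxypentan-2-yl)oxy]phenyl}-7-methoxy-4H-chromen-4-one F7. Compound F7 is then coupled under Mitsunobu conditions with the 7-OH of 1 to give 5.

**Step 1.**
- Double etherification of the diol and a difficult separation from the phosphine oxide and the excess diol are the likely problems.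
- The fallback replaces redox condensation by alkylative opening of an activated diol, which stops by itself after one displacement. It sets out from 2 and 1 and comes back at 3. Compound 2 is converted (SOCl2, then RuCl3, NaIO4) into the cyclic sulfate trans-4,6-dimethyl-1,3,2-dioxathiane 2,2-dioxide F8. The 7-phenoxide of 1 (K2CO3, DMF) opens it with inversion to the hydrogen sulfate monoester F9. Mild acid hydrolysis (catalytic H2SO4, H2O, THF) cleaves the S–O bond with retention to give 3.

## Further compounds

F1 | step 4 | 7-[(syn-4-hydroxypentan-2-yl)oxy]-5-methoxy-3-(4-methoxyphenyl)-4H-chromen-4-one | CC(O)CC(C)Oc1cc(OC)c2c(=O)c(-c3ccc(OC)cc3)coc2c1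
F2 | step 4 | 7-[(syn-4-hydroxypentan-2-yl)oxy]-8-iodo-5-methoxy-3-(4-methoxyphenyl)-4H-chromen-4-one | CC(O)CC(C)Oc1cc(OC)c2c(=O)c(-c3ccc(OC)cc3)coc2c1I
F3 | step 4 | 3'-iodoprunetin, 5-hydroxy-3-(4-hydroxy-3-iodophenyl)-7-methoxy-4H-chromen-4-one | O=c1c(-c2ccc(O)c(I)c2)coc2cc(OC)cc(O)c12
F4 | step 4 | anti-2-{[8-iodo-5-methoxy-3-(4-methoxyphenyl)-4-oxo-4H-chromen-7-yl]oxy}-4-[4-(5-hydroxy-7-methoxy-4-oxo-4H-chromen-3-yl)-2-iodophenoxy]pentane | CC(Oc1ccc(cc1I)-c1coc2cc(OC)cc(O)c2c1=O)CC(C)Oc1cc(OC)c2c(=O)c(-c3ccc(OC)cc3)coc2c1I
F5 | step 4 | anti-2-{[8-iodo-5-methoxy-3-(4-methoxyphenyl)-4-oxo-4H-chromen-7-yl]oxy}-4-[4-(5,7-dimethoxy-4-oxo-4H-chromen-3-yl)-2-iodophenoxy]pentane | CC(Oc1ccc(cc1I)-c1coc2cc(OC)cc(OC)c2c1=O)CC(C)Oc1cc(OC)c2c(=O)c(-c3ccc(OC)cc3)coc2c1I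
F6 | step 5 | (M)-4',7''-O,O-(anti-pentane-2,4-diyl)bisoflavolin D | CC1CC(C)Oc2cc(O)c3c(=O)c(-c4ccc(O)cc4)coc3c2-c2cc(ccc2O1)-c1coc2cc(O)cc(O)c2c1=O
F7 | step 2 | 5-hydroxy-3-{4-[(syn-4-hydroxypentan-2-yl)oxy]phenyl}-7-methoxy-4H-chromen-4-one | CC(O)CC(C)Oc1ccc(cc1)-c1coc2cc(OC)cc(O)c2c1=O
F8 | step 1 | trans-4,6-dimethyl-1,3,2-dioxathiane 2,2-dioxide | CC1CC(C)OS(=O)(=O)O1
F9 | step 1 | syn-4-{[5-hydroxy-3-(4-methoxyphenyl)-4-oxo-4H-chromen-7-yl]oxy}pentan-2-yl hydrogen sulfate | CC(OS(=O)(=O)O)CC(C)Oc1cc(O)c2c(=O)c(-c3ccc(OC)cc3)coc2c1
A1 | alternative 1 | 8-iodo-5,7-dimethoxy-3-(4-methoxyphenyl)-4H-chromen-4-one | O=c1c(-c2ccc(OC)cc2)coc2c(I)c(OC)cc(OC)c12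
A2 | alternative 1 | 5,7-dimethoxy-3-[4-methoxy-3-(4,4,5,5-tetramethyl-1,3,2-dioxaborolan-2-yl)phenyl]-4H-chromen-4-one | O=c1c(-c2ccc(OC)c(B3OC(C)(C)C(C)(C)O3)c2)coc2cc(OC)cc(OC)c12
A3 | alternative 1 | racemic hexa-O-methylbisoflavolin D | O=c1c(-c2ccc(OC)c(-c3c(OC)cc(OC)c4c(=O)c(-c5ccc(OC)cc5)coc34)c2)coc2cc(OC)cc(OC)c12
A4 | alternative 2 | genistein, 5,7-dihydroxy-3-(4-hydroxyphenyl)-4H-chromen-4-one | O=c1c(-c2ccc(O)cc2)coc2cc(O)cc(O)c12
A5 | alternative 3 | bis-deoxybenzoin, 2-{4-hydroxy-3-[2,4,6-trihydroxy-3-(4-hydroxyphenylacetyl)phenyl]phenyl}-1-(2,4,6-trihydroxyphenyl)ethanone | O=C(Cc1ccc(O)c(c1)-c1c(O)cc(O)c(C(=O)Cc2ccc(O)cc2)c1O)c1c(O)cc(O)cc1O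
A6 | alternative 3 | 3',6''-linked genistein dimer | O=c1c(-c2ccc(O)c(-c3c(O)cc4occ(-c5ccc(O)cc5)c(=O)c4c3O)c2)coc2cc(O)cc(O)c12
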